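**Strategy**

The 33-membered ring (lactone chain C1–C32, counted from the carbonyl carbon to the O-bearing carbon) is an unbranched polymethylene lactone without stereocentres, so a ring bond far from the ester can be made as an alkene and then erased. The disconnection is C13–C14: this is exactly where erucic acid carries its Z double bond, so C1–C13 come from erucic acid and C14–C32 from icos-19-en-1-ol. The precursor is their open-chain ester. One operation closes the macrocycle by ring-closing olefin metathesis between the terminal vinyl group and the internal C13 olefin, expelling dec-1-ene, and hydrogenates the new C13=C14 bond in the same flask.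

Key step: step 3

Remark: compounds 1, 2 and 6 are taken as commercial. The alkene of the not-isolated macrocycle 8 is expected as an E/Z mixture and is written without geometry, since it is hydrogenated in the same operation.

**Route**

Step 1
Reactants: 1 11-bromoundec-1-ene; 2 9-bromononan-1-ol
Product: 5 icos-19-en-1-ol, via undec-10-enylmagnesium bromide 3 (not isolated), via chloromagnesium 9-bromononan-1-olate 4 (not isolated)
Conditions: 1 (1.3 equiv), Mg turnings, THF, 45 °C (gives 3); 2, MeMgCl (1.0 equiv), THF, −20 °C (gives 4); then 3 into 4, Li2CuCl4 (3 mol%), THF, −20 °C to rt; 1 M HCl
Reagents that add atoms: none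
Why: A Kochi-type Li2CuCl4-catalysed cross-coupling of a primary alkyl Grignard reagent with a primary alkyl bromide should form the C(sp3)–C(sp3) bond of the C20 chain, the hydroxyl being masked in the flask as its chloromagnesium alkoxide, which the Grignard reagent does not attack; no stereocentre is formed.

Step 2
Reactants: 5 icos-19-en-1-ol; 6 erucic acid, (Z)-docos-13-enoic acid
Product: 7 icos-19-en-1-yl (Z)-docos-13-enoate
Conditions: DCC (1.2 equiv), DMAP (10 mol%), CH2Cl2, 0 °C to rt
Reagents that add atoms: none
Why: In this Steglich esterification DCC activates the carboxylic acid and DMAP transfers the acyl group to the primary alcohol under neutral conditions that leave both olefins untouched.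

Step 3
Reactants: 7 icos-19-en-1-yl (Z)-docos-13-enoate
Product: 9 oxacyclotritriacontan-2-one (dotriacontan-32-olide), via oxacyclotritriacont-14-en-2-one 8 (not isolated)
Conditions: second-generation Grubbs catalyst (H2IMes)(PCy3)Cl2Ru=CHPh (5 mol%), CH2Cl2 (2 mM), 40 °C, Ar sparge; concentrate; then Pd/C (10 wt%), H2 (1 atm), EtOAc, rt
Reagents that add atoms: none
Why: The ruthenium benzylidene should first exchange onto the terminal vinyl group of the icosenyl chain, after which the chain-end ruthenium alkylidene adds across the Z olefin at C13 of the docosenoyl chain in a [2+2] step and cycloreversion of the ruthenacyclobutane forms C13=C14, closes the ring and sends the nonylidene tail out as dec-1-ene (Chauvin mechanism). The closest known reaction type is macrocyclic ring-closing olefin metathesis of ω-alkenyl esters of unsaturated fatty acids, telescoped with heterogeneous hydrogenation of the crude cycloalkene 8 over Pd/C, to which the lactone is inert. The single 33-membered ring closes end to end by intramolecular metathesis of the chain-end carbene onto the remote internal olefin, a strain-free macrocyclisation under ring–chain equilibrium control. No stereocentre is created, and the E/Z mixture expected for 8 is of no account because hydrogen removes the double bond. The step needs ring closure to win over oligomerisation and must avoid double-bond migration: the 2 mM dilution and the reversibility of metathesis on an unstrained chain should let oligomers back-bite to the monomeric ring, while the mild temperature keeps ruthenium hydride isomerisation, which would give ring-size homologues, low. The substrate secures the ring size, because it holds only two olefins, one at each future ring carbon (C13 and C14), so no other ring can form directly.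

**Compound list**

1 | 11-bromoundec-1-ene | C=CCCCCCCCCCBr | starting material
2 | 9-bromononan-1-ol | OCCCCCCCCCBr | starting material
3 | undec-10-enylmagnesium bromide | C=CCCCCCCCCC[Mg]Br | intermediate
4 | chloromagnesium 9-bromononan-1-olate | BrCCCCCCCCCO[Mg]Cl | intermediate
5 | icos-19-en-1-ol | C=CCCCCCCCCCCCCCCCCCCO | intermediate
6 | erucic acid, (Z)-docos-13-enoic acid | CCCCCCCC/C=C\CCCCCCCCCCCC(=O)O | starting material
7 | icos-19-en-1-yl (Z)-docos-13-enoate | CCCCCCCC/C=C\CCCCCCCCCCCC(=O)OCCCCCCCCCCCCCCCCCCC=C | intermediate
8 | oxacyclotritriacont-14-en-2-one (E/Z mixture, geometry not defined) | O=C1CCCCCCCCCCCC=CCCCCCCCCCCCCCCCCCCO1 | intermediate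
9 | oxacyclotritriacontan-2-one (dotriacontan-32-olide) | O=C1CCCCCCCCCCCCCCCCCCCCCCCCCCCCCCCO1 | target

**Summary**

Total step count: 3
Longest linear sequence: 3 steps (1 and 2 to 5, then 7, then 9)

**Steps most likely to fail**

Step 3. The dec-1-ene set free by the ring closure is not volatile, stays in the dilute solution and keeps re-entering the metathesis equilibrium. Ring-opening cross-metathesis and chain-end capping may therefore hold back complete ring closure, and any open-chain ester left would be hydrogenated to a wax ester that is hard to separate; double-bond migration may also blur the ring size. Fallback: setting out from compound 7, the nonyl tail is first cut off by ethenolysis (first-generation Grubbs catalyst Cl2(PCy3)2Ru=CHPh, ethene 10 bar, toluene, 40 °C). This should give the α,ω-diene icos-19-en-1-yl tetradec-13-enoate F1 and dec-1-ene, which is removed under vacuum. Ring-closing metathesis of F1 (second-generation Grubbs catalyst, CH2Cl2, 2 mM, 40 °C, Ar sparge) is then driven by irreversible loss of ethene and comes back to the route at compound 8, which is hydrogenated to 9 as in step 3.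

Step 1. The chloromagnesium bromoalkoxide may aggregate and react slowly, so that homocoupling of the Grignard reagent, halogen–magnesium exchange and reduction of the bromide compete with the cross-coupling. Fallback: setting out from compound 2, the hydroxyl is protected as its tetrahydropyranyl ether (3,4-dihydro-2H-pyran, PPTS, CH2Cl2) to give racemic 2-[(9-bromononyl)oxy]oxane F2. This soluble neutral bromide is coupled with Grignard reagent 3 (Li2CuCl4 cat., THF, −20 °C to rt) to give racemic 2-(icos-19-en-1-yloxy)oxane F3. Acetal exchange (PPTS, MeOH, 50 °C) then comes back to the route at compound 5.

Step 2. Slow acylation of the waxy, poorly soluble C20 alcohol may let the activated acid rearrange by O-to-N acyl shift to an unreactive N-acylurea, and the urea may be hard to remove from the waxy ester. Fallback: setting out from compound 6, the acid is converted with oxalyl chloride (cat. DMF, CH2Cl2, 0 °C to rt) into (Z)-docos-13-enoyl chloride F4, which acylates 5 in CH2Cl2 with pyridine and comes back to the route at compound 7.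

**Further compounds**

F1 | step 3 | icos-19-en-1-yl tetradec-13-enoate | C=CCCCCCCCCCCCC(=O)OCCCCCCCCCCCCCCCCCCC=C
F2 | step 1 | 2-[(9-bromononyl)oxy]oxane (racemic) | BrCCCCCCCCCOC1CCCCO1
F3 | step 1 | 2-(icos-19-en-1-yloxy)oxane (racemic) | C=CCCCCCCCCCCCCCCCCCCOC1CCCCO1
F4 | step 2 | (Z)-docos-13-enoyl chloride | CCCCCCCC/C=C\CCCCCCCCCCCC(=O)Cl
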